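**Retrosynthetic overview**

- The tridepside is cut at its two aryl ester bonds (ring A acyl to O4 of ring B, ring B acyl to O4 of ring C). Three benzyl groups (O2 of ring B, O2 and the carboxyl of ring C) fall in one final hydrogenolysis.
- The plan rests on ring C: C1 bears the carboxyl, C6 the methyl, and C2 and C4 bear meta oxygens around unsubstituted C3. A vinylketene (giving C2, C5, C6, C1) and an oxygenated terminal alkyne (giving C3, C4) assemble exactly this pattern, with O2 free and O4 silylated.
- Ring C is the only ring built: photochemical Wolff rearrangement of benzyl (2E)-5-diazo-3-methyl-4-oxopent-2-enoate in the presence of (triisopropylsilyloxy)ethyne forms C2–C3 and C4–C5, then C1–C2.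
- The diazoketone comes from butane-2,3-dione by Wittig olefination and detrifluoroacetylative diazo transfer, so that no free diazoalkane meets the electron-poor alkene. The ynol silyl ether comes from a formate-derived ynolate.
- Rings A and B come from the aromatic pool: 3,4,6-trimethoxy-2-methylbenzoic acid from 2,4-dimethoxy-6-methylbenzaldehyde, and ring B from orcinaldehyde with the formyl group as masked carboxyl.

Key step: step 4

Remark on the chemistry: the target has no stereocentre; the only stereochemical element is the E geometry of the enoate, carried from the Wittig product to the dienylketene. (Triisopropylsilyloxy)ethyne is assumed not to be purchasable and is made in step 3.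

**Route**

Step 1
Reactants: 1 butane-2,3-dione; 2 benzyl 2-(triphenyl-λ5-phosphanylidene)acetate
Product: 3 benzyl (2E)-3-methyl-4-oxopent-2-enoate
Conditions: 1 (3 equiv), CH2Cl2, 0 °C → rt, slow addition of 2
Reagents that add atoms: none
Why: Wittig olefination with a stabilised ylide: the 1,2-diketone is an activated ketone, reversible oxaphosphetane formation should give mainly the E enone (acetyl trans to the ester), the remaining carbonyl is deactivated by conjugation, and the excess of volatile diketone suppresses double olefination.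

Step 2
Reactants: 3 benzyl (2E)-3-methyl-4-oxopent-2-enoate
Product: 5 benzyl (2E)-5-diazo-3-methyl-4-oxopent-2-enoate, via trifluoroacetyl ketone 4 (not isolated)
Conditions: LiN(SiMe3)2, THF, −78 °C (3 added to the base); CF3CO2CH2CF3, −78 °C; aq HCl work-up; then MsN3, Et3N, H2O (1 equiv), MeCN, rt
Reagents that add atoms: methanesulfonyl azide CS(=O)(=O)N=[N+]=[N-] (the two diazo nitrogens of 5); 2,2,2-trifluoroethyl trifluoroacetate O=C(OCC(F)(F)F)C(F)(F)F (CF3CO group of 4 only, lost again)
Why: Detrifluoroacetylative diazo transfer (a Regitz-type reaction): the kinetic lithium enolate at the acetyl methyl group is acylated by the trifluoroethyl ester, and the activated 1,3-diketone 4 takes the diazo group from the sulfonyl azide with loss of the trifluoroacetyl group; no free diazoalkane is present to add as a dipole to the electron-poor alkene, which is why this route is preferred to acylating a diazoalkane with the corresponding enoyl chloride, and the E geometry is not touched.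

Step 3
Reactants: 6 ethyl formate; 7 dibromomethane; 8 triisopropylsilyl trifluoromethanesulfonate
Product: 10 (triisopropylsilyloxy)ethyne, via lithium ethynolate 9 (not isolated)
Conditions: 7 (1.1 equiv), lithium 2,2,6,6-tetramethylpiperidide (2.2 equiv), THF, −78 °C; 6; n-BuLi (1.1 equiv), −78 → 0 °C; 8 (2.2 equiv), −78 → 0 °C; distillation
Reagents that add atoms: lithium 2,2,6,6-tetramethylpiperidide [Li]N1C(C)(C)CCCC1(C)C and n-butyllithium [Li]CCCC (lithium counter-ion of 9 only; no atoms in 10)
Why: Kowalski ynolate formation followed by O-silylation: LiCHBr2 adds to the formate, the derived dibromo enolate undergoes bromine–lithium exchange, and the β-oxido carbenoid rearranges with 1,2-shift and loss of LiBr to lithium ethynolate 9, which the bulky silyl triflate should trap on oxygen (small silyl groups go to carbon) to give the terminal ynol silyl ether.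

Step 4
Reactants: 5 benzyl (2E)-5-diazo-3-methyl-4-oxopent-2-enoate; 10 (triisopropylsilyloxy)ethyne
Product: 15 benzyl 2-hydroxy-6-methyl-4-(triisopropylsilyloxy)benzoate, via vinylketene 11 (not isolated), via cyclobutenone 12 (not isolated), via dienylketene 13 (not isolated), via cyclohexadienone 14 (not isolated)
Conditions: hν (medium-pressure mercury lamp through Pyrex, or 365 nm LEDs), 10 (1.5 equiv), degassed ClCH2CH2Cl (0.3 M), 20 °C; then 80 °C in the dark
Reagents that add atoms: none
Why: Danheiser benzannulation in its photochemical Wolff variant with a siloxyalkyne: light expels N2 from 5 with 1,2-shift of the alkenyl group (Wolff rearrangement) to give vinylketene 11, and the nucleophilic CH terminus of ynol ether 10 attacks the ketene carbonyl carbon in a polarised [2+2] cycloaddition that forms C2–C3 and C4–C5 and gives cyclobutenone 12. Cyclobutenone 12 opens, photochemically or on warming, by reversible four-electron electrocyclic cleavage to dienylketene 13, and ring C closes by thermal disrotatory six-electron electrocyclisation between C1 and C2 to cyclohexadienone 14, which enolises to phenol 15. The ketene carbon becomes C2 with its free OH, the alkyne carbons become C3–H and C4–OSi, and the diazoketone supplies C5, C6 with its methyl and C1 with its ester, so the two oxygens of ring C emerge differentiated; no stereocentre is formed. The step needs the regiochemistry of the [2+2] addition, which the opposite polarisation of ketene and ynol ether secures, and it needs the E geometry of the enoate to survive, because only then does the ester stand trans to the ketene arm, point outward in the electrocyclisation, and stay unable to close through its carbonyl oxygen onto the ketene as a 6-benzyloxypyran-2-one. Irradiation above 300 nm into the diazoketone band, an excess of 10 that traps 11 as it forms, and completion of the ring closure in the dark are the measures against E to Z isomerisation. A β-ester on the vinylketene is an untried substituent in this annulation, but it should raise the electrophilicity of the ketene towards 10 and acidify the proton lost in the final enolisation.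

Step 5
Reactants: 15 benzyl 2-hydroxy-6-methyl-4-(triisopropylsilyloxy)benzoate
Product: 16 benzyl 2-(benzyloxy)-6-methyl-4-(triisopropylsilyloxy)benzoate
Conditions: BnOH, PPh3, diisopropyl azodicarboxylate, THF, 0 °C → rt
Reagents that add atoms: benzyl alcohol OCc1ccccc1 (benzyl group; its oxygen leaves with phosphorus)
Why: Mitsunobu etherification with the chelated but sufficiently acidic phenol as pronucleophile: the neutral conditions spare the aryl silyl ether and the benzyl ester, and the O2 left free by the annulation is thereby distinguished for good from the silylated O4.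

Step 6
Reactants: 16 benzyl 2-(benzyloxy)-6-methyl-4-(triisopropylsilyloxy)benzoate
Product: 17 benzyl 2-(benzyloxy)-4-hydroxy-6-methylbenzoate
Conditions: Bu4NF, AcOH, THF, 0 °C
Reagents that add atoms: none
Why: Fluoride cleavage of the aryl silyl ether, driven by the Si–F bond; the acetic acid buffer keeps the liberated phenoxide from attacking the benzyl ester.

Step 7
Reactants: 18 2,4-dimethoxy-6-methylbenzaldehyde
Product: 20 2,4-dimethoxy-6-methylphenol, via aryl formate 19 (not isolated)
Conditions: mCPBA, CH2Cl2, 0 °C → rt; aq NaHCO3 wash; then K2CO3 (cat.), MeOH, rt, under N2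
Reagents that add atoms: 3-chloroperbenzoic acid OOC(=O)c1cccc(Cl)c1 (one oxygen)
Why: Baeyer–Villiger (Dakin-type) oxidation: in the Criegee adduct the electron-rich aryl group migrates in preference to hydrogen to give aryl formate 19, which mild methanolysis converts into the phenol.

Step 8
Reactants: 20 2,4-dimethoxy-6-methylphenol
Product: 21 1,2,5-trimethoxy-3-methylbenzene
Conditions: MeI, K2CO3, acetone, reflux
Reagents that add atoms: iodomethane CI
Why: Williamson O-methylation of the phenoxide; the air-sensitive electron-rich phenol is alkylated directly after step 7.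

Step 9
Reactants: 21 1,2,5-trimethoxy-3-methylbenzene
Product: 23 3,4,6-trimethoxy-2-methylbenzaldehyde, via iminium chloride 22 (not isolated)
Conditions: POCl3, DMF, 0 → 60 °C; then H2O
Reagents that add atoms: N,N-dimethylformamide CN(C)C=O (formyl carbon; also the NMe2 group of 22); water O (carbonyl oxygen); phosphoryl chloride O=P(Cl)(Cl)Cl (chloride counter-ion of 22 only)
Why: Vilsmeier–Haack formylation: C4 of 21 is ortho to the C3 methyl and the C5 methoxy group and para to the coplanar C1 methoxy group, and it is less hindered than C6 between two methoxy groups, as in the formylation of orcinol dimethyl ether, so the formyl group should enter between CH3 and OCH3 (to be confirmed by an NOE between CHO and CH3).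

Step 10
Reactants: 23 3,4,6-trimethoxy-2-methylbenzaldehyde
Product: 24 3,4,6-trimethoxy-2-methylbenzoic acid
Conditions: NaClO2, NaH2PO4, 2-methylbut-2-ene, t-BuOH/H2O, rt
Reagents that add atoms: sodium chlorite [Na+].[O-]Cl=O (one oxygen)
Why: Pinnick oxidation: chlorous acid oxidises the hindered electron-rich aldehyde, and the alkene scavenges the hypochlorous acid that would otherwise chlorinate the arene.

Step 11
Reactants: 24 3,4,6-trimethoxy-2-methylbenzoic acid; 25 2,4-dihydroxy-6-methylbenzaldehyde (orcinaldehyde)
Product: 27 4-formyl-3-hydroxy-5-methylphenyl 3,4,6-trimethoxy-2-methylbenzoate, via acid chloride 26 (not isolated)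
Conditions: (COCl)2, DMF (cat.), CH2Cl2, 0 °C → rt, evaporate; then 25, Et3N, DMAP (cat.), CH2Cl2, 0 °C
Reagents that add atoms: oxalyl chloride O=C(Cl)C(=O)Cl (chlorine of 26 only; none remains in 27)
Why: Acylation of a phenol by an acid chloride: the 2,6-disubstituted acid is activated as chloride 26, and only the unchelated, more acidic 4-OH of 25 should react, the 2-OH being held in a hydrogen bond to the formyl group.

Step 12
Reactants: 27 4-formyl-3-hydroxy-5-methylphenyl 3,4,6-trimethoxy-2-methylbenzoate
Product: 28 3-(benzyloxy)-4-formyl-5-methylphenyl 3,4,6-trimethoxy-2-methylbenzoate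
Conditions: BnBr, K2CO3, DMF, rt → 50 °C
Reagents that add atoms: benzyl bromide BrCc1ccccc1
Why: Williamson benzylation of the chelated phenol; the aryl ester is flanked by OCH3 and CH3 and should resist carbonate and phenoxide at this temperature.

Step 13
Reactants: 28 3-(benzyloxy)-4-formyl-5-methylphenyl 3,4,6-trimethoxy-2-methylbenzoate
Product: 29 2-(benzyloxy)-6-methyl-4-[(3,4,6-trimethoxy-2-methylbenzoyl)oxy]benzoic acid
Conditions: NaClO2, NaH2PO4, 2-methylbut-2-ene, t-BuOH/H2O/THF, rt
Reagents that add atoms: sodium chlorite [Na+].[O-]Cl=O (one oxygen)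
Why: Pinnick oxidation releases the carboxyl of ring B from its formyl mask under conditions that leave the aryl ester and the benzyl ether intact.

Step 14
Reactants: 29 2-(benzyloxy)-6-methyl-4-[(3,4,6-trimethoxy-2-methylbenzoyl)oxy]benzoic acid; 17 benzyl 2-(benzyloxy)-4-hydroxy-6-methylbenzoate
Product: 31 benzyl 2-(benzyloxy)-4-({2-(benzyloxy)-6-methyl-4-[(3,4,6-trimethoxy-2-methylbenzoyl)oxy]benzoyl}oxy)-6-methylbenzoate, via acid chloride 30 (not isolated)
Conditions: (COCl)2, DMF (cat.), CH2Cl2, 0 °C → rt, evaporate; then 17, Et3N, DMAP (cat.), CH2Cl2, 0 °C → rt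
Reagents that add atoms: oxalyl chloride O=C(Cl)C(=O)Cl (chlorine of 30 only; none remains in 31)
Why: Esterification through the acid chloride of the 2,6-disubstituted acid with the single free phenol of 17; every ester carbonyl present is doubly ortho-substituted, so acyl scrambling between phenoxides should not compete.

Step 15
Reactants: 31 benzyl 2-(benzyloxy)-4-({2-(benzyloxy)-6-methyl-4-[(3,4,6-trimethoxy-2-methylbenzoyl)oxy]benzoyl}oxy)-6-methylbenzoate
Product: 32 2-hydroxy-4-({2-hydroxy-6-methyl-4-[(3,4,6-trimethoxy-2-methylbenzoyl)oxy]benzoyl}oxy)-6-methylbenzoic acid (CNP0328932.0)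
Conditions: H2 (1 atm), 10% Pd/C, EtOAc, rt
Reagents that add atoms: none
Why: Catalytic hydrogenolysis cleaves the benzyl ester and both benzyl ethers at their benzylic C–O bonds, while aryl esters and aryl methyl ethers are inert; there is no stereocentre to set.

**Compound list**

1 | butane-2,3-dione | CC(=O)C(C)=O | starting material
2 | benzyl 2-(triphenyl-λ5-phosphanylidene)acetate | O=C(C=P(c1ccccc1)(c1ccccc1)c1ccccc1)OCc1ccccc1 | starting material
3 | benzyl (2E)-3-methyl-4-oxopent-2-enoate | CC(=O)/C(C)=C/C(=O)OCc1ccccc1 | intermediate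
4 | benzyl (2E)-6,6,6-trifluoro-3-methyl-4,6-dioxohex-2-enoate | O=C(CC(=O)/C(C)=C/C(=O)OCc1ccccc1)C(F)(F)F | intermediate
5 | benzyl (2E)-5-diazo-3-methyl-4-oxopent-2-enoate | [N-]=[N+]=CC(=O)/C(C)=C/C(=O)OCc1ccccc1 | intermediate
6 | ethyl formate | CCOC=O | starting material
7 | dibromomethane | BrCBr | starting material
8 | triisopropylsilyl trifluoromethanesulfonate | CC(C)[Si](OS(=O)(=O)C(F)(F)F)(C(C)C)C(C)C | starting material
9 | lithium ethynolate | [Li+].[O-]C#C | intermediate
10 | (triisopropylsilyloxy)ethyne | C#CO[Si](C(C)C)(C(C)C)C(C)C | intermediate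
11 | benzyl (2E)-3-methyl-5-oxopenta-2,4-dienoate | O=C=C/C(C)=C/C(=O)OCc1ccccc1 | intermediate
12 | benzyl (2E)-3-[4-oxo-2-(triisopropylsilyloxy)cyclobut-2-en-1-yl]but-2-enoate (racemic) | O=C1C=C(O[Si](C(C)C)(C(C)C)C(C)C)C1/C(C)=C/C(=O)OCc1ccccc1 | intermediate
13 | benzyl (2E,4E)-3-methyl-7-oxo-5-(triisopropylsilyloxy)hepta-2,4,6-trienoate | O=C=C/C(O[Si](C(C)C)(C(C)C)C(C)C)=C\C(C)=C\C(=O)OCc1ccccc1 | intermediate
14 | benzyl 2-methyl-6-oxo-4-(triisopropylsilyloxy)cyclohexa-2,4-diene-1-carboxylate (racemic) | O=C1C=C(O[Si](C(C)C)(C(C)C)C(C)C)C=C(C)C1C(=O)OCc1ccccc1 | intermediate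
15 | benzyl 2-hydroxy-6-methyl-4-(triisopropylsilyloxy)benzoate | Cc1cc(O[Si](C(C)C)(C(C)C)C(C)C)cc(O)c1C(=O)OCc1ccccc1 | intermediate
16 | benzyl 2-(benzyloxy)-6-methyl-4-(triisopropylsilyloxy)benzoate | Cc1cc(O[Si](C(C)C)(C(C)C)C(C)C)cc(OCc2ccccc2)c1C(=O)OCc1ccccc1 | intermediate
17 | benzyl 2-(benzyloxy)-4-hydroxy-6-methylbenzoate | Cc1cc(O)cc(OCc2ccccc2)c1C(=O)OCc1ccccc1 | intermediate
18 | 2,4-dimethoxy-6-methylbenzaldehyde | COc1cc(C)c(C=O)c(OC)c1 | starting material
19 | 2,4-dimethoxy-6-methylphenyl formate | COc1cc(C)c(OC=O)c(OC)c1 | intermediate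
20 | 2,4-dimethoxy-6-methylphenol | COc1cc(C)c(O)c(OC)c1 | intermediate
21 | 1,2,5-trimethoxy-3-methylbenzene | COc1cc(C)c(OC)c(OC)c1 | intermediate
22 | N-methyl-N-[(3,4,6-trimethoxy-2-methylphenyl)methylidene]methanaminium chloride | COc1cc(OC)c(C=[N+](C)C)c(C)c1OC.[Cl-] | intermediate
23 | 3,4,6-trimethoxy-2-methylbenzaldehyde | COc1cc(OC)c(C=O)c(C)c1OC | intermediate
24 | 3,4,6-trimethoxy-2-methylbenzoic acid | COc1cc(OC)c(C(=O)O)c(C)c1OC | intermediate
25 | 2,4-dihydroxy-6-methylbenzaldehyde (orcinaldehyde) | Cc1cc(O)cc(O)c1C=O | starting material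
26 | 3,4,6-trimethoxy-2-methylbenzoyl chloride | COc1cc(OC)c(C(=O)Cl)c(C)c1OC | intermediate
27 | 4-formyl-3-hydroxy-5-methylphenyl 3,4,6-trimethoxy-2-methylbenzoate | COc1cc(OC)c(C(=O)Oc2cc(C)c(C=O)c(O)c2)c(C)c1OC | intermediate
28 | 3-(benzyloxy)-4-formyl-5-methylphenyl 3,4,6-trimethoxy-2-methylbenzoate | COc1cc(OC)c(C(=O)Oc2cc(C)c(C=O)c(OCc3ccccc3)c2)c(C)c1OC | intermediate
29 | 2-(benzyloxy)-6-methyl-4-[(3,4,6-trimethoxy-2-methylbenzoyl)oxy]benzoic acid | COc1cc(OC)c(C(=O)Oc2cc(C)c(C(=O)O)c(OCc3ccccc3)c2)c(C)c1OC | intermediate
30 | 2-(benzyloxy)-6-methyl-4-[(3,4,6-trimethoxy-2-methylbenzoyl)oxy]benzoyl chloride | COc1cc(OC)c(C(=O)Oc2cc(C)c(C(=O)Cl)c(OCc3ccccc3)c2)c(C)c1OC | intermediate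
31 | benzyl 2-(benzyloxy)-4-({2-(benzyloxy)-6-methyl-4-[(3,4,6-trimethoxy-2-methylbenzoyl)oxy]benzoyl}oxy)-6-methylbenzoate | COc1cc(OC)c(C(=O)Oc2cc(C)c(C(=O)Oc3cc(C)c(C(=O)OCc4ccccc4)c(OCc4ccccc4)c3)c(OCc3ccccc3)c2)c(C)c1OC | intermediate
32 | 2-hydroxy-4-({2-hydroxy-6-methyl-4-[(3,4,6-trimethoxy-2-methylbenzoyl)oxy]benzoyl}oxy)-6-methylbenzoic acid | COc1cc(OC)c(C(=O)Oc2cc(C)c(C(=O)Oc3cc(C)c(C(=O)O)c(O)c3)c(O)c2)c(C)c1OC | target

**Step count**

Total: 15 steps. Longest linear sequence: 9 steps (steps 7 to 15, from 18 to 32). The ring C branch (steps 1, 2, 4, 5, 6) joins at step 14, with step 3 as a one-step side branch.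

**Steps most likely to fail**

Step 4 (key step). The enoate may isomerise from E to Z under irradiation, at the diazoketone or the vinylketene stage, after which the ester carbonyl oxygen closes onto the ketene and material is diverted to a pyranone. The ketene may also oligomerise if its capture by the ynol ether is slow, and the acceptor-substituted dienylketene may close sluggishly. Fallback: ring C is taken from the aromatic pool in place of the annulation; the fallback sets out from orcinaldehyde 25 and comes back to the route at 15. Silylation of the unchelated 4-OH (i-Pr3SiCl, imidazole, CH2Cl2, 0 °C) should give 2-hydroxy-6-methyl-4-(triisopropylsilyloxy)benzaldehyde F1. Pinnick oxidation (NaClO2, NaH2PO4, 2-methylbut-2-ene) should give 2-hydroxy-6-methyl-4-(triisopropylsilyloxy)benzoic acid F2. Alkylation of the carboxylate alone (BnBr, KHCO3, DMF, rt) then gives 15.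

Step 2. The lithium enolate, or the amide base itself, may add in conjugate fashion to the doubly activated alkene of 3, or deprotonation may occur at the C3 methyl group (vinylogous to the ester), so that oligomers form in place of the trifluoroacetyl ketone. Fallback: a route without any metal enolate, setting out from 3 and coming back at 5. Soft enolisation (Me3SiOTf, Et3N, CH2Cl2, 0 °C) should give benzyl (2E)-3-methyl-4-(trimethylsilyloxy)penta-2,4-dienoate F3. N-Bromosuccinimide (THF, 0 °C) converts it into benzyl (2E)-5-bromo-3-methyl-4-oxopent-2-enoate F4. N,N'-Ditosylhydrazine with DBU (THF, 0 °C) then turns the bromomethyl ketone into 5 by N-alkylation and twofold sulfinate elimination.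

Step 3. With a formate the carbenoid rearrangement needs a hydride rather than a carbon group to shift and may stall. The unsubstituted ynolate may also oligomerise, silylation may go to carbon to give the silylketene, and the volatile, acid-sensitive terminal ynol ether may be lost on isolation. Fallback: the silyloxy group is replaced by tert-butoxy; the fallback sets out from diazoketone 5 and comes back at 17. Potassium tert-butoxide and trichloroethylene (THF, −78 °C → rt) give 2-{[(E)-1,2-dichloroethenyl]oxy}-2-methylpropane F5. n-BuLi (2.2 equiv, THF, −78 → −40 °C, then MeOH) gives tert-butoxyethyne F6. Annulation of 5 with F6 under the conditions of step 4 (excess alkyne removed before heating) should give benzyl 4-(tert-butoxy)-2-hydroxy-6-methylbenzoate F7. Mitsunobu benzylation as in step 5 gives benzyl 2-(benzyloxy)-4-(tert-butoxy)-6-methylbenzoate F8, and CF3CO2H in CH2Cl2 at 0 °C cleaves the tert-butyl ether to 17.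

**Further compounds**

F1 | step 4 | 2-hydroxy-6-methyl-4-(triisopropylsilyloxy)benzaldehyde | Cc1cc(O[Si](C(C)C)(C(C)C)C(C)C)cc(O)c1C=O
F2 | step 4 | 2-hydroxy-6-methyl-4-(triisopropylsilyloxy)benzoic acid | Cc1cc(O[Si](C(C)C)(C(C)C)C(C)C)cc(O)c1C(=O)O
F3 | step 2 | benzyl (2E)-3-methyl-4-(trimethylsilyloxy)penta-2,4-dienoate | C=C(O[Si](C)(C)C)/C(C)=C/C(=O)OCc1ccccc1
F4 | step 2 | benzyl (2E)-5-bromo-3-methyl-4-oxopent-2-enoate | BrCC(=O)/C(C)=C/C(=O)OCc1ccccc1
F5 | step 3 | 2-{[(E)-1,2-dichloroethenyl]oxy}-2-methylpropane | CC(C)(C)O/C(Cl)=C\Cl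
F6 | step 3 | tert-butoxyethyne | C#COC(C)(C)C
F7 | step 3 | benzyl 4-(tert-butoxy)-2-hydroxy-6-methylbenzoate | Cc1cc(OC(C)(C)C)cc(O)c1C(=O)OCc1ccccc1
F8 | step 3 | benzyl 2-(benzyloxy)-4-(tert-butoxy)-6-methylbenzoate | Cc1cc(OC(C)(C)C)cc(OCc2ccccc2)c1C(=O)OCc1ccccc1
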